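## Structural features

The target is a flavanone: benzene ring A is fused to a 2,3-dihydropyran-4-one ring C, and benzene ring B is attached through C1' to C2 of ring C. C2 is the only stereocentre (S) and has no stereogenic neighbour. It is benzylic, bears the ring oxygen O1 and lies beta to the C4 carbonyl, so its configuration is lost whenever ring C opens to the 2'-hydroxychalcone under base or, in a 4'-hydroxy compound, to a quinone methide. Ring A has the phloroglucinol pattern: the 5-OH is locked in a hydrogen bond to C4=O, and the 7-OH is a vinylogous acid and the most acidic site. Ring B carries the 4'-methoxy group and, ortho to it at C3', a 3-methylbut-2-enyl (prenyl) chain. The trisubstituted olefin of that chain is sensitive to strong acid (hydration, or cyclisation to a 2,2-dimethylchroman when the neighbouring oxygen is a free phenol), to hydrogenation and to electrophilic oxidants. The real difficulty is site selection, not skeleton building: one C5 unit must go to C3' of ring B although C6 and C8 of ring A are far more nucleophilic, and only the 4'-OH of three phenols must be methylated. The key step uses the free 4'-OH of ring B as the activating and orienting group for an enzyme-held allyl cation. It also uses the fact that C3' and C5' are exchanged by rotation about the C2–C1' bond, so either ortho position gives the same C3'–C1'' bond.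

## Logic of the disconnections

7 to 6: the O7–H of 7 is traced back to an O7–CH2OCH3 acetal. The cut adds no skeletal simplicity; it keeps the most acidic phenol masked until the 4'-oxygen has been methylated. The forward step needs acid mild enough to spare the prenyl olefin and C2. This is eased because the 4'-oxygen of 6 is already an ether and cannot cyclise onto the prenyl group.

6 to 5: the O4'–CH3 bond is cut. The methyl group must come after the C–C bond formation because the prenylation needs the free 4'-OH. The forward step must methylate the 4'-OH only, leave the chelated 5-OH alone, and avoid base strong enough to open ring C.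

5 to 4: the O7–CH2OCH3 bond is cut, which leads to a compound without protecting groups. The forward step must alkylate once, at the most acidic phenol, under conditions that do not epimerise C2.

4 to 3 and 2: the C3'–C1'' bond is cut. It is the only carbon–carbon bond of the target that is missing from an abundant chiral-pool flavanone. 3 brings rings A, B and C and the (S) centre ready-made, so no ring and no stereocentre has to be built. The forward step must overrule the intrinsic reactivity order (ring A before ring B, oxygen before carbon) and run at neutral pH; only positioning of both partners in an enzyme pocket is expected to do this.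

2 to 1: the C1''–O bond of the allylic diphosphate is cut. 2 is costly and labile, whereas 1 is a bulk chemical, so one step suffices. The forward step must be a clean SN2 displacement without allylic transposition or solvolysis, and the product must be isolated without acid.

## Other disconnections considered

Alternative 1: The cut is the C3=C4 bond of ring C, with the C4 ketone read as its silyl enol ether.
- **Forward key step:** the triene A1 already has O1 joined to the (S)-configured benzylic carbon bearing ring B and a vinyl group, and holds the ring A acetyl group as its tert-butyldimethylsilyl enol ether. RuCl2(=CHPh)(H2IMes)(PCy3), the second-generation Grubbs catalyst, would close it to the 4-silyloxy-2H-chromene A2. Desilylation and removal of the two methoxymethyl groups would then lead to 7.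
- **In its favour:** ring C is closed by a neutral olefin metathesis and not by an oxa-Michael addition, so the chalcone equilibrium is avoided during ring formation. The 4'-methoxy and 3'-prenyl groups arrive with the ring B fragment, so no phenol has to be told apart on the flavanone. On that point, and in needing no protein, it is better than the chosen plan.
- **Against it here:** the prenyl group of A1 is a third olefin and can be truncated by cross-metathesis with the ruthenium methylidene. The enol ether is 1,1-disubstituted and flanked by two ortho substituents, so closure should be slow and need heat. The C2–O1 bond of A1 and A2 is allylic, benzylic to an anisole ring and attached to a phenoxide leaving group, so ionisation or a sigmatropic shift threatens the stereocentre; in A2 a reversible six-electron ring opening of the 2H-chromene adds to this. That stereocentre must first be made in a separate asymmetric step.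
- **Comparison:** on structure it builds a ring and a stereocentre that the chosen plan takes from the chiral pool. On mechanism both plans rest on an unproven selectivity: a metal carbene choosing among three olefins against an enzyme choosing between two rings. On step economy it should need about twice as many steps as the chosen five.

Alternative 2: The cuts are O1–C2 and C3–C4, which divide ring C into the salicylaldehyde A3 and the styrene A4.
- **Forward key step:** a confined chiral Brønsted acid (an N-triflyl phosphoramide of a 3,3'-diaryl-BINOL or an imidodiphosphorimidate) activates the aldehyde of A3. The styrene terminus of A4 adds to it and the phenol oxygen closes onto the benzylic carbon, giving the 2,4-cis flavan-4-ol A5 with both stereocentres. Oxidation of the C4 carbinol and removal of the acetates would give 7.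
- **In its favour:** it is the most convergent of the four plans. Two bonds, ring C and the C2 centre come from two achiral fragments in one catalytic, atom-economical step. On convergence and bonds formed per step it is better than the chosen plan, and it also needs no protein.
- **Against it here:** A4 contains a p-alkoxystyrene and a trisubstituted olefin, and both are acid-sensitive. The prenyl olefin can compete for the proton or the oxocarbenium ion, and the styrene can oligomerise. The C2–O1 bond of A5 is a p-methoxybenzylic ether that can re-ionise under the catalyst and erode the enantiomeric purity. A3 must carry acyl groups to tame the phloroglucinol ring; these lower the basicity of its carbonyl and can migrate to the free ortho hydroxyl. The C4 stereocentre is made only to be oxidised away, and the final deacylation must avoid base.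
- **Comparison:** on structure it creates the stereocentre that the chosen plan inherits, and it pays a redox detour at C4. On mechanism both key steps are attacks of cation-like electrophiles on electron-rich pi systems; in the chosen plan the cation is enclosed by protein, here the second olefin of the substrate is exposed to the acid. On step economy it should need about seven to eight steps with a longest sequence near five, so it is roughly equal in length of sequence and worse in total.

Alternative 3: The cut is the C2–C1' bond.
- **Forward key step:** 5,7-bis(methoxymethoxy)chromone A6 and the arylboronic acid A7 would be joined under Pd(OCOCF3)2 (divalent palladium) with the enantiomer of the tert-butyl pyridine–oxazoline ligand that delivers (2S). The sequence is transmetalation, enantio-determining insertion of the C2=C3 bond into the aryl–palladium bond, and protonation of the palladium enolate, giving the flavanone A8. Acid would then remove both methoxymethyl groups and give 7.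
- **In its favour:** C2 is set irreversibly in a carbon–carbon bond formation under catalyst control. The plan is wholly chemical, gives either enantiomer and analogues, and does not depend on the optical purity of a purchased natural product. The ring B pattern is fixed in A7 and the endgame is two steps. On these points it is better than the chosen plan.
- **Against it here:** the cationic divalent palladium can bind or functionalise the prenyl olefin of A7 (isomerisation, allylic activation, oxypalladation). The electron-rich A7 is prone to protodeboronation. A6 is a doubly donor-substituted and therefore weakly electrophilic chromone with a substituent peri to the carbonyl. A6 and A7 each need several steps.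
- **Comparison:** on structure the chosen plan forms no stereocentre, while this plan forms it with a catalyst; both must then carry C2 through an acidic deprotection, so they are equal there. On mechanism a transition metal must ignore a spectator olefin, against an enzyme that must ignore a more nucleophilic ring. On step economy it should be about equal in longest sequence and longer in total, but better for scale-up.

Key step: step 2

Assumption: commercial (2S)-naringenin is taken to be of high enantiomeric purity (to be confirmed by chiral HPLC), because the route transfers the C2 configuration and does not create it; the prenyltransferase is taken to be available by routine heterologous expression. The stereodescriptors and SMILES of 3, 4 and 7 were checked against each other (O1 > C1' > C3 > H at C2 in all three) and needed no correction.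

## Route

Step 1
Reactants: 1 1-bromo-3-methylbut-2-ene (prenyl bromide)
Product: 2 dimethylallyl diphosphate (3-methylbut-2-en-1-yl diphosphate), isolated as its tris-ammonium salt
Conditions: (n-Bu4N)3HP2O7 (2 equiv), MeCN, rt, 2 h; Dowex 50WX8 (NH4+ form), aq. NH4HCO3; cellulose chromatography; lyophilise, store at −20 °C
Reagents that add atoms: tris(tetra-n-butylammonium) hydrogen diphosphate, CCCC[N+](CCCC)(CCCC)CCCC.CCCC[N+](CCCC)(CCCC)CCCC.CCCC[N+](CCCC)(CCCC)CCCC.OP(=O)([O-])OP(=O)([O-])[O-]
Why: SN2 displacement of a primary allylic bromide by the hydrogen diphosphate trianion in a dipolar aprotic solvent is the standard synthesis of allylic diphosphates; the excess of nucleophile suppresses double alkylation, and cation exchange at slightly basic pH avoids the acid-promoted ionisation to which allylic diphosphates are prone.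

Step 2
Reactants: 3 (2S)-naringenin; 2 dimethylallyl diphosphate
Product: 4 licoflavanone, (2S)-5,7-dihydroxy-2-[4-hydroxy-3-(3-methylbut-2-enyl)phenyl]chroman-4-one
Conditions: recombinant His6-tagged AnaPT-type dimethylallyltryptophan synthase prenyltransferase, 2 (2 equiv), Tris·HCl 50 mM pH 7.5, CaCl2 10 mM, DMSO 5% v/v, 37 °C, 16–24 h; EtOAc extraction, reversed-phase chromatography
Reagents that add atoms: none
Why: The enzyme binds the diphosphate of 2 to a ring of basic residues inside its barrel and ionises it to a dimethylallyl cation–diphosphate ion pair that is stabilised by cation–pi contacts with aromatic side chains. Bound 3 presents C3' of ring B, ortho to the activating 4'-OH, to the primary carbon C1'' of the cation; electrophilic aromatic substitution of the Friedel–Crafts type gives an arenium ion, and loss of the C3' proton in the pocket restores ring B and leaves the new C3'–C1'' bond. The closest known reaction type is aromatic C-prenylation by soluble dimethylallyltryptophan synthase enzymes, a family whose members accept flavanones and other hydroxylated aromatics besides indoles. No ring is closed and no stereocentre is formed; C2 is a spectator. At pH 7.5 and 37 °C the 4'-OH is essentially un-ionised, so opening of ring C through a quinone methide or chalcone should be slow on the time scale of the incubation and the (S) configuration should be kept. The step needs site selectivity for C3' over the intrinsically more nucleophilic C6 and C8 of ring A, carbon over oxygen alkylation, attack through the primary and not the tertiary allyl terminus, and mono- over bis-prenylation. All of these are expected from the fixed geometry of cation and acceptor in the active site and not from substrate reactivity; the substrate contributes the free 4'-OH and the rotational equivalence of C3' and C5', so that either ortho position gives 4. Calcium ions raise the rate of this enzyme family without being essential, and the excess of 2 compensates for its background hydrolysis.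

Step 3
Reactants: 4 licoflavanone
Product: 5 (2S)-5-hydroxy-2-[4-hydroxy-3-(3-methylbut-2-enyl)phenyl]-7-(methoxymethoxy)chroman-4-one
Conditions: MOMCl (1.1 equiv), iPr2NEt (1.5 equiv), CH2Cl2, 0 °C, 1–2 h
Reagents that add atoms: chloromethyl methyl ether, COCCl
Why: This is a Williamson-type O-alkylation of a phenol with an alpha-chloro ether, and its chemoselectivity follows acidity: the 7-OH is a vinylogous carboxylic acid and the only phenol ionised by the amine, the 5-OH is held in the hydrogen bond to C4=O, and the 4'-OH is less acidic and flanked by the prenyl group. A tertiary amine in CH2Cl2 at 0 °C should be too weak to open ring C, so C2 is retained.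

Step 4
Reactants: 5 (2S)-5-hydroxy-2-[4-hydroxy-3-(3-methylbut-2-enyl)phenyl]-7-(methoxymethoxy)chroman-4-one
Product: 6 (2S)-5-hydroxy-7-(methoxymethoxy)-2-[4-methoxy-3-(3-methylbut-2-enyl)phenyl]chroman-4-one
Conditions: TMSCHN2 (2 M in hexanes, 2 equiv), iPr2NEt (1 equiv), MeCN–MeOH 9:1, 0 °C to rt, 12–16 h; AcOH quench
Reagents that add atoms: trimethylsilyldiazomethane, C[Si](C)(C)C=[N+]=[N-]
Why: This is the O-methylation of a phenol by trimethylsilyldiazomethane in the presence of methanol: the phenol protonates the diazo carbon, methanol removes the silyl group, and the methyldiazonium ion transfers its methyl group to the phenol oxygen with loss of N2. With the 7-OH blocked and the 5-OH chelated, the 4'-OH is the only phenol free to react. In the acetonitrile-rich medium the amine only hydrogen-bonds to the phenol, so the concentration of free 4'-phenoxide, the species that could open ring C, stays low and C2 should be retained.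

Step 5
Reactants: 6 (2S)-5-hydroxy-7-(methoxymethoxy)-2-[4-methoxy-3-(3-methylbut-2-enyl)phenyl]chroman-4-one
Product: 7 4'-O-methyllicoflavanone, (2S)-5,7-dihydroxy-2-[4-methoxy-3-(3-methylbut-2-enyl)phenyl]chroman-4-one
Conditions: HCl (1 M) in MeOH–H2O 9:1, 45 °C, 2 h; aq. NaHCO3 work-up
Reagents that add atoms: none
Why: This is an acid-catalysed cleavage of a phenolic methoxymethyl acetal by transacetalisation to methanol. Because the 4'-oxygen is now a methyl ether, the acid-promoted cyclisation of an ortho-prenyl phenol to a 2,2-dimethylchroman cannot occur, and dilute acid at moderate temperature should neither hydrate the trisubstituted olefin nor open ring C, so C2 stays (S).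

## Compound list

1 | 1-bromo-3-methylbut-2-ene (prenyl bromide) | CC(C)=CCBr | starting material
2 | dimethylallyl diphosphate (3-methylbut-2-en-1-yl diphosphate; isolated and used as its tris-ammonium salt, drawn as the free acid) | CC(C)=CCOP(=O)(O)OP(=O)(O)O | intermediate
3 | (2S)-naringenin, (2S)-5,7-dihydroxy-2-(4-hydroxyphenyl)chroman-4-one | Oc1ccc([C@@H]2CC(=O)c3c(O)cc(O)cc3O2)cc1 | starting material
4 | licoflavanone, (2S)-5,7-dihydroxy-2-[4-hydroxy-3-(3-methylbut-2-enyl)phenyl]chroman-4-one | Oc1ccc([C@@H]2CC(=O)c3c(O)cc(O)cc3O2)cc1CC=C(C)C | intermediate
5 | (2S)-5-hydroxy-2-[4-hydroxy-3-(3-methylbut-2-enyl)phenyl]-7-(methoxymethoxy)chroman-4-one | Oc1ccc([C@@H]2CC(=O)c3c(O)cc(OCOC)cc3O2)cc1CC=C(C)C | intermediate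
6 | (2S)-5-hydroxy-7-(methoxymethoxy)-2-[4-methoxy-3-(3-methylbut-2-enyl)phenyl]chroman-4-one | COc1ccc([C@@H]2CC(=O)c3c(O)cc(OCOC)cc3O2)cc1CC=C(C)C | intermediate
7 | 4'-O-methyllicoflavanone, (2S)-5,7-dihydroxy-2-[4-methoxy-3-(3-methylbut-2-enyl)phenyl]chroman-4-one | COc1ccc([C@@H]2CC(=O)c3c(O)cc(O)cc3O2)cc1CC=C(C)C | target

## Step count and least certain steps

Total: 5 steps. Longest linear sequence: 5 steps (1, 2, 4, 5, 6, 7); 4 steps counted from 3.

Step 2 (key step). The most likely failures are insufficient turnover and loss of site selectivity (alkylation at C6 of ring A or at oxygen, or a second prenylation). The enzyme family evolved for indoles and should accept a flavanone with modest efficiency, the substrate is poorly soluble in buffer, and 2 hydrolyses in the background.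
- **Fallback:** it sets out from 3 and rejoins the route at 5, replacing steps 2 and 3 by chemistry in which the regiochemistry is fixed intramolecularly.
- The 7-OH of 3 would be masked under the conditions of step 3 to give (2S)-7-O-(methoxymethyl)naringenin F1.
- Palladium-catalysed allylic etherification of the 4'-OH with isobutyl 2-methylbut-3-en-2-yl carbonate (Pd(PPh3)4, zerovalent palladium, THF, 0 °C to rt) places the phenoxide on the tertiary terminus of the allyl complex and would give the 1,1-dimethylallyl aryl ether, (2S)-5-hydroxy-7-(methoxymethoxy)-2-{4-[(2-methylbut-3-en-2-yl)oxy]phenyl}chroman-4-one F2.
- An aromatic Claisen rearrangement (toluene, 110 °C) would then carry the allyl unit, with exchange of its termini, to the ortho carbon C3' and give 5. The para position is blocked and the two ortho positions are equivalent.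

Step 3. The most likely failures are over-alkylation at the 4'-oxygen and partial loss of the C2 configuration through base-induced opening of ring C, since selection rests only on the acidity gap between two phenols.
- **Fallback:** it sets out from 4 and rejoins the route at 7. It selects the 7-OH by a redox condensation that engages only the most acidic phenol and uses a mask that is removed without acid.
- Mitsunobu etherification of 4 with allyl alcohol (PPh3, diisopropyl azodicarboxylate, THF, 0 °C) would give (2S)-7-(allyloxy)-5-hydroxy-2-[4-hydroxy-3-(3-methylbut-2-enyl)phenyl]chroman-4-one F3.
- Methylation as in step 4 would give (2S)-7-(allyloxy)-5-hydroxy-2-[4-methoxy-3-(3-methylbut-2-enyl)phenyl]chroman-4-one F4.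
- Allyl transfer to morpholine under Pd(PPh3)4 (zerovalent palladium, THF, rt), which leaves the unactivated prenyl olefin untouched, would give 7.

Step 4. The most likely failures are slow methyl transfer to the hindered, weakly acidic 4'-OH, methylation of the chelated 5-OH if the reaction is forced, and erosion of enantiomeric purity by reversible opening of ring C in the presence of the amine.
- **Fallback:** it sets out from 5 and rejoins the route at 6. The diazonium methyl transfer is replaced by activation of methanol as an alkoxyphosphonium ion.
- Mitsunobu methylation (MeOH, PPh3, diisopropyl azodicarboxylate, THF, 0 °C to rt) engages the 4'-OH at low temperature without amine base and leaves the chelated 5-OH alone. No compound beyond those of the main route is formed (entry F0).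

## Further compounds

F1 | step 2 | (2S)-5-hydroxy-2-(4-hydroxyphenyl)-7-(methoxymethoxy)chroman-4-one | Oc1ccc([C@@H]2CC(=O)c3c(O)cc(OCOC)cc3O2)cc1
F2 | step 2 | (2S)-5-hydroxy-7-(methoxymethoxy)-2-{4-[(2-methylbut-3-en-2-yl)oxy]phenyl}chroman-4-one | C=CC(C)(C)Oc1ccc([C@@H]2CC(=O)c3c(O)cc(OCOC)cc3O2)cc1
F3 | step 3 | (2S)-7-(allyloxy)-5-hydroxy-2-[4-hydroxy-3-(3-methylbut-2-enyl)phenyl]chroman-4-one | Oc1ccc([C@@H]2CC(=O)c3c(O)cc(OCC=C)cc3O2)cc1CC=C(C)C
F4 | step 3 | (2S)-7-(allyloxy)-5-hydroxy-2-[4-methoxy-3-(3-methylbut-2-enyl)phenyl]chroman-4-one | COc1ccc([C@@H]2CC(=O)c3c(O)cc(OCC=C)cc3O2)cc1CC=C(C)C
F0 | step 4 | none | none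
A1 | alternative 1 | tert-butyl{[1-(2-{[(1S)-1-(4-methoxy-3-(3-methylbut-2-enyl)phenyl)prop-2-en-1-yl]oxy}-4,6-bis(methoxymethoxy)phenyl)ethenyl]oxy}dimethylsilane | COc1ccc([C@H](C=C)Oc2cc(OCOC)cc(OCOC)c2C(=C)O[Si](C)(C)C(C)(C)C)cc1CC=C(C)C
A2 | alternative 1 | (2S)-4-(tert-butyldimethylsilyloxy)-5,7-bis(methoxymethoxy)-2-[4-methoxy-3-(3-methylbut-2-enyl)phenyl]-2H-chromene | COc1ccc([C@@H]2C=C(O[Si](C)(C)C(C)(C)C)c3c(OCOC)cc(OCOC)cc3O2)cc1CC=C(C)C
A3 | alternative 2 | 4,6-diacetoxy-2-hydroxybenzaldehyde | CC(=O)Oc1cc(O)c(C=O)c(OC(C)=O)c1
A4 | alternative 2 | 4-methoxy-3-(3-methylbut-2-enyl)styrene | COc1ccc(C=C)cc1CC=C(C)C
A5 | alternative 2 | (2S,4S)-5,7-diacetoxy-4'-methoxy-3'-prenylflavan-4-ol (2,4-cis) | COc1ccc([C@@H]2C[C@H](O)c3c(OC(C)=O)cc(OC(C)=O)cc3O2)cc1CC=C(C)C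
A6 | alternative 3 | 5,7-bis(methoxymethoxy)-4H-chromen-4-one | O=c1ccoc2cc(OCOC)cc(OCOC)c12
A7 | alternative 3 | [4-methoxy-3-(3-methylbut-2-enyl)phenyl]boronic acid | COc1ccc(B(O)O)cc1CC=C(C)C
A8 | alternative 3 | (2S)-5,7-bis(methoxymethoxy)-4'-methoxy-3'-prenylflavanone | COc1ccc([C@@H]2CC(=O)c3c(OCOC)cc(OCOC)cc3O2)cc1CC=C(C)C
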